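The pitfall is to read an induction period as a gas shortage for the whole run.

- larch: L 0.12 M; X 67 mM (held); run made earlier
- flask: L 0.25 M; X 67 mM (held); time 8.0 min

larch run (percent of the L charged)

| time / s | E / % | L / % |
|---|---|---|
| 10.0 | 0.4 | 98.9 |
| 20.0 | 1.1 | 98.3 |
| 50.0 | 6.0 | 93.7 |

(scatter of a reading: 0.5 percentage points)

- at the start none of X is in solution
- Z is what X becomes in solution

- E at 8.0 min, in percent of the L charged
- concentration of Z in solution at 2.0 min, in percent of saturation
- the change that raises the amount of E at 8.0 min, in percent of the L charged most ("none" if none brings more than 2 percentage points) (red / teal / none)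
- amount of E at 8.0 min, in percent of the L charged, after red

- red: doubling the transfer coefficient of X, all else as stated
- teal: doubling the saturation concentration of X, all else as stated

1. I take E to form at a rate proportional to [L][Z]. With [Z] held near saturation, [L] falls first order (pseudo-first-order), and E in per cent does not change with the charge. With [Z] held far below saturation, the mM per minute equal the supply of dissolving X, and E in per cent falls as the charge rises.

2. I carry the turnover per L, 0.0980 min⁻¹: the slope of E between the last two larch readings, as a fraction of the charge. Scatter puts about 0.0141 min⁻¹ on it.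

3. Over 8.0 min in the flask, first order gives a conversion of L of 54.3%. Fixed mM per minute give 37.6%.

4. Now the question turned round: a yield of 69% needs a mean turnover 1.49 times the larch slope, so [Z] at those larch readings would have to stand at 0.671 of its mean level in the flask. I commit to about 54.3%, with [Z] high by 2.0 min. Teal lifts the ceiling on [Z], so I choose teal.

5. The forecast, “Rising E with an induction period means X must first dissolve”, gives 69%, 36%, teal and 84%.

6. The flask gives 45.7%, 83.7%, teal and 48.1%.

    X ⇌ Z, rate k1*(csat - [Z]) (kL = 0.0430 s⁻¹)
    L + Z → E (k = 0.0300 M⁻¹ s⁻¹)
    Z + E → D (k = 0.00800 M⁻¹ s⁻¹)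
    2 L → Q (k = 7.10 × 10⁻⁴ M⁻¹ s⁻¹)
    Z ⇌ J (K = 7.30, k = 0.00170 s⁻¹)

At 2.0 min, [Z] in the flask stands at 83.7% of saturation, and by 8.0 min the flask has lost 59.6% of its L, nearer 54.3% than 37.6%. In the neighbouring flask, the same but for a quarter of the charge of L, at 0.062 M, the same turnover again gives 54.3%. That flask ends with E at 49.9% and has lost 58.9% of its L.

The earlier runs and the new flask are simulated with constants of no real substance, noise included.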